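**Assumption:** the target SMILES carries no stereodescriptor and the molecule has no stereocentre, so the 8,8''-biaryl axis is left unassigned and the route gives the compound as drawn, with the axis formed without control.

## Retrosynthetic overview

1. Target ⇒ its 5,5'',7,7''-tetra-O-benzyl ether; hydrogenolysis comes last and the two 4'-OMe groups ride through from the aldehyde.
2. Both pyranone rings (rings C) ⇒ a 2'-hydroxy bichalcone by iodine/DMSO oxidative cyclisation; the only free phenols sit next to the biaryl bond, which fixes the 8,8''-linkage.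
3. Bichalcone ⇒ 3,3'-diacetyl-2,2'-dihydroxy-4,4',6,6'-tetrakis(benzyloxy)biphenyl + 2 × 4-methoxybenzaldehyde by a twofold intermolecular Claisen–Schmidt aldol condensation (key C–C bonds, the future C2–C3 of each flavone; brings in rings B).
4. Biaryl diketone ⇒ Ullmann homocoupling of a 3-iodo-2-(methoxymethoxy)-4,6-bis(benzyloxy)acetophenone ⇐ 2,4,6-trihydroxyacetophenone (dibenzylation, ortho-iodination, MOM protection).
5. Ring order: rings A are bought and joined A–A first, rings B arrive with the aldehyde, the two rings C are closed last.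

## Route

**Step 1**
Reactants: 1 2,4,6-trihydroxyacetophenone
Product: 2 1-[2,4-bis(benzyloxy)-6-hydroxyphenyl]ethan-1-one
Conditions: BnBr (2.1 equiv), K2CO3 (2.2 equiv), DMF, 0 °C → rt
Reagents that add atoms: benzyl bromide, BrCc1ccccc1
Why: Williamson ether synthesis that stops at the 4,6-dibenzyl ether because the remaining ortho hydroxyl is hydrogen bonded to the acetyl carbonyl and is the least nucleophilic oxygen.

**Step 2**
Reactants: 2 1-[2,4-bis(benzyloxy)-6-hydroxyphenyl]ethan-1-one
Product: 3 1-[4,6-bis(benzyloxy)-2-hydroxy-3-iodophenyl]ethan-1-one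
Conditions: BnMe3N·ICl2 (1.05 equiv), CaCO3, CH2Cl2–MeOH, rt
Reagents that add atoms: benzyltrimethylammonium dichloroiodate, C[N+](C)(C)Cc1ccccc1.Cl[I-]Cl
Why: Electrophilic aromatic iodination in which the free, chelated phenol is the strongest activating group and directs the single iodine to the ortho position C3, while CaCO3 buffers the HCl so the benzyl ethers survive.

**Step 3**
Reactants: 3 1-[4,6-bis(benzyloxy)-2-hydroxy-3-iodophenyl]ethan-1-one
Product: 4 1-[4,6-bis(benzyloxy)-3-iodo-2-(methoxymethoxy)phenyl]ethan-1-one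
Conditions: NaH (1.2 equiv), DMF, 0 °C; then MOMCl, 0 °C → rt
Reagents that add atoms: chloromethyl methyl ether, COCCl
Why: Williamson-type O-alkylation of the sodium phenoxide with the reactive alpha-chloro ether, where full deprotonation overcomes the hydrogen bond and the ortho crowding and the phenol is far more acidic than the methyl ketone.

**Step 4**
Reactants: 4 1-[4,6-bis(benzyloxy)-3-iodo-2-(methoxymethoxy)phenyl]ethan-1-one (two molecules)
Product: 5 1,1'-[4,4',6,6'-tetrakis(benzyloxy)-2,2'-bis(methoxymethoxy)biphenyl-3,3'-diyl]di(ethan-1-one)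
Conditions: activated Cu powder (6 equiv), DMF, 150 °C, Ar
Reagents that add atoms: none
Why: Ullmann reductive homocoupling of an aryl iodide on copper, the classical way to tetra-ortho-oxygenated biphenyls, tolerates ketone, benzyl ether and acetal groups and forms the future C8–C8'' bond exactly where the iodine marks the site.

**Step 5**
Reactants: 5 1,1'-[4,4',6,6'-tetrakis(benzyloxy)-2,2'-bis(methoxymethoxy)biphenyl-3,3'-diyl]di(ethan-1-one)
Product: 6 1,1'-[4,4',6,6'-tetrakis(benzyloxy)-2,2'-dihydroxybiphenyl-3,3'-diyl]di(ethan-1-one)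
Conditions: HCl (1.25 M in MeOH), THF, 40 °C
Reagents that add atoms: none
Why: Acid-catalysed acetal exchange to methanol removes the two MOM groups, leaves benzyl ethers and ketones untouched and frees exactly the phenols that will become O1 and O1''.

**Step 6**
Reactants: 6 1,1'-[4,4',6,6'-tetrakis(benzyloxy)-2,2'-dihydroxybiphenyl-3,3'-diyl]di(ethan-1-one); 7 4-methoxybenzaldehyde (3 equiv)
Product: 9 (2E,2'E)-1,1'-[4,4',6,6'-tetrakis(benzyloxy)-2,2'-dihydroxybiphenyl-3,3'-diyl]bis[3-(4-methoxyphenyl)prop-2-en-1-one] (the bichalcone), via bis-aldol adduct 8 (not isolated)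
Conditions: KOH (50% aq.), EtOH–THF, rt, 48 h; then 1 M HCl
Reagents that add atoms: none
Why: Twofold Claisen–Schmidt (crossed aldol) condensation in which each methyl ketone enolate adds to the non-enolisable aldehyde and E1cB loss of water from the aldol 8 gives the conjugated, thermodynamically preferred E-enone, the new C–C bonds being the future C2–C3 and C2''–C3'' bonds.

**Step 7**
Reactants: 9 the (2E,2'E)-bichalcone
Product: 10 5,5'',7,7''-tetrakis(benzyloxy)-4',4'''-dimethoxy-8,8''-biflavone
Conditions: I2 (0.2 equiv), DMSO, 130 °C; aq. Na2S2O3 work-up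
Reagents that add atoms: none
Why: Iodine-mediated oxidative cyclisation of a 2'-hydroxychalcone (oxa-Michael closure, alpha-iodination and loss of HI, with DMSO reoxidising HI to I2) closes both pyranone rings through the only free phenols, which lie next to the biaryl bond and so fix the 8,8''-connectivity.

**Step 8**
Reactants: 10 5,5'',7,7''-tetrakis(benzyloxy)-4',4'''-dimethoxy-8,8''-biflavone
Product: 11 5,5'',7,7''-tetrahydroxy-4',4'''-dimethoxy-8,8''-biflavone
Conditions: H2 (1 atm), 10% Pd/C, THF–MeOH, rt
Reagents that add atoms: none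
Why: Palladium-catalysed hydrogenolysis cleaves the four benzylic C–O bonds at room temperature and 1 atm, conditions under which the aryl methyl ethers and the flavone C2=C3 bond (a vinylogous ester) are inert.

## Compound list

1 | 2,4,6-trihydroxyacetophenone | CC(=O)c1c(O)cc(O)cc1O | starting material
2 | 1-[2,4-bis(benzyloxy)-6-hydroxyphenyl]ethan-1-one | CC(=O)c1c(O)cc(OCc2ccccc2)cc1OCc1ccccc1 | intermediate
3 | 1-[4,6-bis(benzyloxy)-2-hydroxy-3-iodophenyl]ethan-1-one | CC(=O)c1c(O)c(I)c(OCc2ccccc2)cc1OCc1ccccc1 | intermediate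
4 | 1-[4,6-bis(benzyloxy)-3-iodo-2-(methoxymethoxy)phenyl]ethan-1-one | CC(=O)c1c(OCOC)c(I)c(OCc2ccccc2)cc1OCc1ccccc1 | intermediate
5 | 1,1'-[4,4',6,6'-tetrakis(benzyloxy)-2,2'-bis(methoxymethoxy)biphenyl-3,3'-diyl]di(ethan-1-one), axis racemic | CC(=O)c1c(OCOC)c(-c2c(OCOC)c(C(C)=O)c(OCc3ccccc3)cc2OCc2ccccc2)c(OCc2ccccc2)cc1OCc1ccccc1 | intermediate
6 | 1,1'-[4,4',6,6'-tetrakis(benzyloxy)-2,2'-dihydroxybiphenyl-3,3'-diyl]di(ethan-1-one), axis racemic | CC(=O)c1c(O)c(-c2c(O)c(C(C)=O)c(OCc3ccccc3)cc2OCc2ccccc2)c(OCc2ccccc2)cc1OCc1ccccc1 | intermediate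
7 | 4-methoxybenzaldehyde | COc1ccc(C=O)cc1 | starting material
8 | bis-aldol adduct: 1,1'-[4,4',6,6'-tetrakis(benzyloxy)-2,2'-dihydroxybiphenyl-3,3'-diyl]bis[3-hydroxy-3-(4-methoxyphenyl)propan-1-one], mixture of diastereomers, not isolated | COc1ccc(C(O)CC(=O)c2c(O)c(-c3c(O)c(C(=O)CC(O)c4ccc(OC)cc4)c(OCc4ccccc4)cc3OCc3ccccc3)c(OCc3ccccc3)cc2OCc2ccccc2)cc1 | intermediate
9 | (2E,2'E)-1,1'-[4,4',6,6'-tetrakis(benzyloxy)-2,2'-dihydroxybiphenyl-3,3'-diyl]bis[3-(4-methoxyphenyl)prop-2-en-1-one] | COc1ccc(/C=C/C(=O)c2c(O)c(-c3c(O)c(C(=O)/C=C/c4ccc(OC)cc4)c(OCc4ccccc4)cc3OCc3ccccc3)c(OCc3ccccc3)cc2OCc2ccccc2)cc1 | intermediate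
10 | 5,5'',7,7''-tetrakis(benzyloxy)-4',4'''-dimethoxy-8,8''-biflavone | COc1ccc(-c2cc(=O)c3c(OCc4ccccc4)cc(OCc4ccccc4)c(-c4c(OCc5ccccc5)cc(OCc5ccccc5)c5c(=O)cc(-c6ccc(OC)cc6)oc45)c3o2)cc1 | intermediate
11 | 5,5'',7,7''-tetrahydroxy-4',4'''-dimethoxy-8,8''-biflavone | COc1ccc(-c2cc(=O)c3c(O)cc(O)c(-c4c(O)cc(O)c5c(=O)cc(-c6ccc(OC)cc6)oc45)c3o2)cc1 | target

## Step count and risks

Total step count: 8. Longest linear sequence: 8 steps (1 → 11).

**Step 4 (Ullmann homocoupling).** Building a tetra-ortho-oxygenated biaryl from an electron-rich iodide can stall or give protodeiodinated monomer. The fallback sets out from compound 2 and comes back to the route at compound 6. Compound 2 is subjected to oxidative dehydrogenative phenol coupling with FeCl3·6H2O adsorbed on SiO2 (solvent-free, about 50 °C), which joins two molecules ortho to the free chelated phenol and gives the biaryl diol 6 directly. The iodide, the MOM ether and the copper step are then not needed. No compound outside the compound list is made (F0).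

**Step 6 (double Claisen–Schmidt condensation).** On the hindered biaryl the second condensation may lag and leave mono-chalcone, or the aldehyde may be consumed by Cannizzaro reaction. The fallback sets out from compound 6 and comes back at compound 10. Compound 6 is deprotonated with LiN(SiMe3)2 (about 7 equiv, THF, −78 °C) and both ketone enolates are C-acylated with 4-methoxybenzoyl chloride in an intermolecular Claisen condensation. This gives 1,1'-[4,4',6,6'-tetrakis(benzyloxy)-2,2'-dihydroxybiphenyl-3,3'-diyl]bis[3-(4-methoxyphenyl)propane-1,3-dione] F1. Cyclodehydration of this bis(1,3-diketone) with catalytic TsOH·H2O in toluene at 90 °C closes both pyranone rings and delivers compound 10 without passing through the bichalcone or an oxidation.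

**Step 7 (iodine/DMSO oxidative cyclisation).** The HI formed at 130 °C can nibble at the 5-O-benzyl groups, and one of the two chalcone arms may stop at the flavanone stage. The fallback sets out from compound 9 and comes back at compound 10. Compound 9 is first cyclised under mild base (NaOAc, EtOH–THF, reflux) by intramolecular oxa-Michael addition to 5,5'',7,7''-tetrakis(benzyloxy)-4',4'''-dimethoxy-8,8''-biflavanone F2 (mixture of diastereomers). This is then dehydrogenated with DDQ in 1,4-dioxane at reflux to compound 10, so that no hydrogen iodide is ever present.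

## Further compounds

F0 | step 4 | none | none
F1 | step 6 | 1,1'-[4,4',6,6'-tetrakis(benzyloxy)-2,2'-dihydroxybiphenyl-3,3'-diyl]bis[3-(4-methoxyphenyl)propane-1,3-dione] | COc1ccc(C(=O)CC(=O)c2c(O)c(-c3c(O)c(C(=O)CC(=O)c4ccc(OC)cc4)c(OCc4ccccc4)cc3OCc3ccccc3)c(OCc3ccccc3)cc2OCc2ccccc2)cc1
F2 | step 7 | 5,5'',7,7''-tetrakis(benzyloxy)-4',4'''-dimethoxy-8,8''-biflavanone (mixture of diastereomers at C2 and C2'') | COc1ccc(C2CC(=O)c3c(OCc4ccccc4)cc(OCc4ccccc4)c(-c4c(OCc5ccccc5)cc(OCc5ccccc5)c5C(=O)CC(c6ccc(OC)cc6)Oc45)c3O2)cc1
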